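**Retrosynthetic overview**

1. Ring A is numbered from its diaryl ether carbon (position 1) to the methoxy carbon (position 2), with bromine at positions 3 and 5; ring B is numbered from its ether carbon (position 1), with OH at position 2 and bromine at positions 4–6. The strategy rests on the two adjacent oxygen-bearing carbons of ring A, positions 1 and 2.
2. Target ⇐ removal of the ring B isopropyl group with BCl3 ⇐ O-methylation at ring A position 2 ⇐ dibromination at ring A positions 3 and 5, directed by a free hydroxyl at position 2 ⇐ 2-(aryloxy)phenol.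
3. 2-(Aryloxy)phenol ⇐ acetate cleavage and protodesilylation at ring A position 6 ⇐ benzannulation of ring A. 3-Acetoxy-2-pyrone supplies ring A positions 2 (its C3) to 5 (its C6), and a trimethylsilyl ynol ether of the ring B phenol supplies position 1 (oxygen-bearing alkyne carbon) and position 6. A [4+2] step followed by loss of CO2 forms the 1–2 and 5–6 bonds of ring A.
4. Silyl ynol ether ⇐ terminal ynol ether ⇐ (Z)-2-chlorovinyl ether ⇐ 2,3,4-tribromo-6-isopropoxyphenol and cis-1,2-dichloroethylene. Only hydroxide, alkoxide and silylamide bases are used, so the three aryl bromides never meet an alkyllithium. The pyrone comes from 3-hydroxy-2-pyrone.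
5. Ring order: ring B is bought as an arene and brominated first; ring A is the only ring constructed (step 6).

Key step: step 6

Remark on the chemistry: the target is achiral; the only stereochemical element in the route is the Z geometry of enol ether 5, which is lost in step 3.

**Route**

Step 1
Reactants: 1 2-isopropoxyphenol
Product: 2 2,3,4-tribromo-6-isopropoxyphenol
Conditions: Br2 (3.2 equiv), NaOAc, AcOH, rt to 40 °C
Reagents that add atoms: bromine, BrBr
Why: Electrophilic aromatic bromination is directed by the free hydroxyl to its para and ortho positions and by the isopropoxy group to its para position, the pattern known for tribromination of guaiacol, while NaOAc buffers the HBr so that the isopropyl ether should survive.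

Step 2
Reactants: 2 2,3,4-tribromo-6-isopropoxyphenol; 3 cis-1,2-dichloroethylene (4 equiv)
Product: 5 1,2,3-tribromo-4-{[(Z)-2-chloroethenyl]oxy}-5-isopropoxybenzene, via chloroacetylene 4 (not isolated)
Conditions: KOH (powdered, 2.5 equiv), DMSO, 60 °C, sealed tube, N2
Reagents that add atoms: none
Why: KOH converts 3 by anti elimination into chloroacetylene 4, and the phenoxide of 2 adds to its unsubstituted carbon with anti protonation to give the Z enol ether, the elimination–addition vinylation of phenols known from the trichloroethylene route to dichlorovinyl ethers.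

Step 3
Reactants: 5 1,2,3-tribromo-4-{[(Z)-2-chloroethenyl]oxy}-5-isopropoxybenzene
Product: 6 1,2,3-tribromo-4-(ethynyloxy)-5-isopropoxybenzene
Conditions: KOtBu (1.5 equiv), THF, 0 °C to rt; pH 7 buffer work-up
Reagents that add atoms: none
Why: In the Z isomer the hydrogen on the oxygen-bearing carbon is anti-periplanar to chlorine, so tert-butoxide should effect E2 dehydrochlorination as in the classical β-halovinyl ether route to alkynyl ethers, and an alkoxide base cannot undergo halogen–metal exchange with the three aryl bromides.

Step 4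
Reactants: 6 1,2,3-tribromo-4-(ethynyloxy)-5-isopropoxybenzene
Product: 8 trimethyl[(2,3,4-tribromo-6-isopropoxyphenoxy)ethynyl]silane, via lithium acetylide 7 (not isolated)
Conditions: LiN(SiMe3)2 (1.2 equiv), THF, −78 °C; Me3SiCl, −78 °C to rt
Reagents that add atoms: chlorotrimethylsilane, C[Si](C)(C)Cl
Why: LiN(SiMe3)2 is basic enough to remove the sp C–H of the ynol ether but neither exchanges with aryl bromides nor metalates the lone C–H of ring B, and the lithium acetylide 7 is then C-silylated by Me3SiCl (alkyne deprotonation–silylation).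

Step 5
Reactants: 9 3-hydroxy-2-pyrone
Product: 10 3-acetoxy-2-pyrone
Conditions: Ac2O, pyridine, DMAP (cat.), CH2Cl2, 0 °C to rt
Reagents that add atoms: acetic anhydride, CC(=O)OC(C)=O
Why: DMAP-catalysed O-acylation of the enolic 3-hydroxyl group with acetic anhydride is standard ester formation.

Step 6
Reactants: 8 trimethyl[(2,3,4-tribromo-6-isopropoxyphenoxy)ethynyl]silane; 10 3-acetoxy-2-pyrone (1.5 equiv)
Product: 12 2-(2,3,4-tribromo-6-isopropoxyphenoxy)-3-(trimethylsilyl)phenyl acetate, via bicyclic lactone 11 (not isolated)
Conditions: toluene (degassed), 150 °C, sealed tube, BHT (cat.)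
Reagents that add atoms: none
Why: The electron-rich alkyne 8 and pyrone 10 should combine in a thermal inverse-electron-demand [4+2] cycloaddition across pyrone C3 and C6 to give the bridged lactone 11, which expels CO2 by retro-[4+2] fragmentation at the reaction temperature and so delivers the benzene ring directly. The closest known reaction type is the Diels–Alder/decarboxylation benzannulation of 2-pyrones with heteroatom-substituted alkynes such as ynamines, alkoxyalkynes, alkynylsilanes and alkynylboronates. Ring A is closed intermolecularly by the cycloaddition, which forms the bond between its positions 1 and 2 and the bond between its positions 5 and 6, and it becomes aromatic in the cycloreversion. No stereocentre survives, because the two bridgehead centres of racemic 11 are lost with CO2. The selectivity needed is regiochemical (the aryloxy carbon must bond to pyrone C3): the oxygen lone pair and the β-silicon effect both make the silyl-bearing carbon the nucleophilic alkyne terminus, which pairs with C6, the most electrophilic diene terminus, and the bulky SiMe3 end also avoids the acetoxy-substituted C3. An aryl ynol ether has no β-hydrogen for the retro-ene ketene fragmentation open to alkyl ynol ethers, so 8 should tolerate the heating.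

Step 7
Reactants: 12 2-(2,3,4-tribromo-6-isopropoxyphenoxy)-3-(trimethylsilyl)phenyl acetate
Product: 13 2-(2,3,4-tribromo-6-isopropoxyphenoxy)phenyl acetate
Conditions: CF3CO2H, CH2Cl2, 0 °C to rt
Reagents that add atoms: none
Why: Ipso-protodesilylation (electrophilic aromatic substitution by H+) is favoured at the silyl-bearing carbon (ring A position 6) because the ortho aryloxy oxygen and the β-silicon effect stabilise the arenium ion and steric strain is relieved, while the acetate and the isopropyl ether are stable to CF3CO2H at room temperature.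

Step 8
Reactants: 13 2-(2,3,4-tribromo-6-isopropoxyphenoxy)phenyl acetate
Product: 14 2-(2,3,4-tribromo-6-isopropoxyphenoxy)phenol
Conditions: K2CO3 (cat.), MeOH, rt
Reagents that add atoms: none
Why: Base-catalysed transesterification (methanolysis of an aryl acetate) frees the hydroxyl at ring A position 2 under conditions that leave the aryl bromides and both ethers untouched.

Step 9
Reactants: 14 2-(2,3,4-tribromo-6-isopropoxyphenoxy)phenol
Product: 15 2,4-dibromo-6-(2,3,4-tribromo-6-isopropoxyphenoxy)phenol
Conditions: Br2 (2.1 equiv), NaOAc, AcOH/CH2Cl2, 0 °C to rt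
Reagents that add atoms: bromine, BrBr
Why: Electrophilic aromatic bromination is controlled by the free hydroxyl at ring A position 2, whose only open ortho (position 3) and para (position 5) sites are brominated, while the weaker aryloxy director and the deactivated tribrominated ring B should not compete.

Step 10
Reactants: 15 2,4-dibromo-6-(2,3,4-tribromo-6-isopropoxyphenoxy)phenol
Product: 16 1,5-dibromo-2-methoxy-3-(2,3,4-tribromo-6-isopropoxyphenoxy)benzene
Conditions: MeI, K2CO3, DMF, rt
Reagents that add atoms: iodomethane, CI
Why: Williamson O-methylation (SN2) of the acidic dibromophenoxide with iodomethane is reliable even for a flanked phenol.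

Step 11
Reactants: 16 1,5-dibromo-2-methoxy-3-(2,3,4-tribromo-6-isopropoxyphenoxy)benzene
Product: 17 3,4,5-tribromo-2-(3,5-dibromo-2-methoxyphenoxy)phenol (target)
Conditions: BCl3, CH2Cl2, −78 to 0 °C; then H2O
Reagents that add atoms: none
Why: BCl3 cleaves isopropyl aryl ethers through a carbocation-like pathway much faster than methyl aryl ethers at low temperature, so the ring B hydroxyl should be freed selectively (Lewis-acid ether dealkylation).

**Compound list**

1 | 2-isopropoxyphenol | CC(C)Oc1ccccc1O | starting material
2 | 2,3,4-tribromo-6-isopropoxyphenol | Oc1c(OC(C)C)cc(Br)c(Br)c1Br | intermediate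
3 | cis-1,2-dichloroethylene | Cl/C=C\Cl | starting material
4 | chloroacetylene | ClC#C | intermediate
5 | 1,2,3-tribromo-4-{[(Z)-2-chloroethenyl]oxy}-5-isopropoxybenzene | Cl/C=C\Oc1c(OC(C)C)cc(Br)c(Br)c1Br | intermediate
6 | 1,2,3-tribromo-4-(ethynyloxy)-5-isopropoxybenzene | C#COc1c(OC(C)C)cc(Br)c(Br)c1Br | intermediate
7 | lithium [(2,3,4-tribromo-6-isopropoxyphenoxy)ethynide] | [Li]C#COc1c(OC(C)C)cc(Br)c(Br)c1Br | intermediate
8 | trimethyl[(2,3,4-tribromo-6-isopropoxyphenoxy)ethynyl]silane | C[Si](C)(C)C#COc1c(OC(C)C)cc(Br)c(Br)c1Br | intermediate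
9 | 3-hydroxy-2-pyrone | O=C1OC=CC=C1O | starting material
10 | 3-acetoxy-2-pyrone | CC(=O)OC1=CC=COC1=O | intermediate
11 | 3-oxo-5-(2,3,4-tribromo-6-isopropoxyphenoxy)-6-(trimethylsilyl)-2-oxabicyclo[2.2.2]octa-5,7-dien-4-yl acetate (racemic) | CC(=O)OC12C(=O)OC(C=C1)C([Si](C)(C)C)=C2Oc1c(OC(C)C)cc(Br)c(Br)c1Br | intermediate
12 | 2-(2,3,4-tribromo-6-isopropoxyphenoxy)-3-(trimethylsilyl)phenyl acetate | CC(=O)Oc1cccc([Si](C)(C)C)c1Oc1c(OC(C)C)cc(Br)c(Br)c1Br | intermediate
13 | 2-(2,3,4-tribromo-6-isopropoxyphenoxy)phenyl acetate | CC(=O)Oc1ccccc1Oc1c(OC(C)C)cc(Br)c(Br)c1Br | intermediate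
14 | 2-(2,3,4-tribromo-6-isopropoxyphenoxy)phenol | Oc1ccccc1Oc1c(OC(C)C)cc(Br)c(Br)c1Br | intermediate
15 | 2,4-dibromo-6-(2,3,4-tribromo-6-isopropoxyphenoxy)phenol | Oc1c(Br)cc(Br)cc1Oc1c(OC(C)C)cc(Br)c(Br)c1Br | intermediate
16 | 1,5-dibromo-2-methoxy-3-(2,3,4-tribromo-6-isopropoxyphenoxy)benzene | COc1c(Br)cc(Br)cc1Oc1c(OC(C)C)cc(Br)c(Br)c1Br | intermediate
17 | 3,4,5-tribromo-2-(3,5-dibromo-2-methoxyphenoxy)phenol | COc1c(Br)cc(Br)cc1Oc1c(O)cc(Br)c(Br)c1Br | target

**Step count**

Total: 11 steps. Longest linear sequence: 10 steps (steps 1–4 and 6–11, from 2-isopropoxyphenol); step 5 is a one-step side branch.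

**Steps most likely to fail**

Step 6. The cycloaddition may be too slow with a pyrone that is only moderately electron-poor, and the ynol ether may polymerise or decompose at the temperature needed; regiochemical leakage is the lesser concern. The fallback forms the diaryl ether by substitution instead of building ring A. It sets out from 2, which undergoes nucleophilic aromatic substitution on 2-fluorobenzaldehyde (K2CO3, DMAc, 130 °C) to give 2-(2,3,4-tribromo-6-isopropoxyphenoxy)benzaldehyde F1. Baeyer–Villiger (Dakin-type) oxidation with mCPBA in CH2Cl2 should then give 2-(2,3,4-tribromo-6-isopropoxyphenoxy)phenyl formate F2. Methanolysis (K2CO3, MeOH) returns to the route at 14.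

Step 2. The hindered, weakly nucleophilic tribromophenoxide may add too slowly to chloroacetylene, so that the alkyne is lost, a second phenoxide adds after over-elimination, or base-induced bromine migration sets in on ring B. The fallback builds the two-carbon unit by SN2 alkylation and sets out from 2. Alkylation with excess 1,2-dibromoethane (K2CO3, DMF, 60 °C) gives 1,2,3-tribromo-4-(2-bromoethoxy)-5-isopropoxybenzene F3. E2 elimination with KOtBu in THF gives the aryl vinyl ether 1,2,3-tribromo-5-isopropoxy-4-(vinyloxy)benzene F4. Addition of Br2 (CH2Cl2, −78 °C) gives 1,2,3-tribromo-4-(1,2-dibromoethoxy)-5-isopropoxybenzene F5. Excess KOtBu in THF then removes HBr twice, by way of 1,2,3-tribromo-4-[(2-bromoethenyl)oxy]-5-isopropoxybenzene F6. This returns to the route at 6.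

Step 3. Dehydrochlorination may be sluggish, and forcing it invites bromine migration on ring B or addition of tert-butoxide to the ynol ether. The fallback replaces chloride by triflate, which eliminates at −78 °C, and sets out from 2. Alkylation with bromoacetaldehyde diethyl acetal (K2CO3, DMF, 120 °C) gives 1,2,3-tribromo-4-(2,2-diethoxyethoxy)-5-isopropoxybenzene F7. Acetal hydrolysis (aqueous CF3CO2H, CHCl3) gives (2,3,4-tribromo-6-isopropoxyphenoxy)acetaldehyde F8. Enol triflation (Tf2O, 2,6-di-tert-butyl-4-methylpyridine, CH2Cl2) gives 2-(2,3,4-tribromo-6-isopropoxyphenoxy)ethenyl trifluoromethanesulfonate F9 as an E/Z mixture. KOtBu in THF at −78 °C then eliminates triflate and returns to the route at 6.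

**Further compounds**

F1 | step 6 | 2-(2,3,4-tribromo-6-isopropoxyphenoxy)benzaldehyde | O=Cc1ccccc1Oc1c(OC(C)C)cc(Br)c(Br)c1Br
F2 | step 6 | 2-(2,3,4-tribromo-6-isopropoxyphenoxy)phenyl formate | O=COc1ccccc1Oc1c(OC(C)C)cc(Br)c(Br)c1Br
F3 | step 2 | 1,2,3-tribromo-4-(2-bromoethoxy)-5-isopropoxybenzene | BrCCOc1c(OC(C)C)cc(Br)c(Br)c1Br
F4 | step 2 | 1,2,3-tribromo-5-isopropoxy-4-(vinyloxy)benzene | C=COc1c(OC(C)C)cc(Br)c(Br)c1Br
F5 | step 2 | 1,2,3-tribromo-4-(1,2-dibromoethoxy)-5-isopropoxybenzene (racemic) | BrCC(Br)Oc1c(OC(C)C)cc(Br)c(Br)c1Br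
F6 | step 2 | 1,2,3-tribromo-4-[(2-bromoethenyl)oxy]-5-isopropoxybenzene (E/Z mixture) | BrC=COc1c(OC(C)C)cc(Br)c(Br)c1Br
F7 | step 3 | 1,2,3-tribromo-4-(2,2-diethoxyethoxy)-5-isopropoxybenzene | CCOC(COc1c(OC(C)C)cc(Br)c(Br)c1Br)OCC
F8 | step 3 | (2,3,4-tribromo-6-isopropoxyphenoxy)acetaldehyde | O=CCOc1c(OC(C)C)cc(Br)c(Br)c1Br
F9 | step 3 | 2-(2,3,4-tribromo-6-isopropoxyphenoxy)ethenyl trifluoromethanesulfonate (E/Z mixture) | O=S(=O)(OC=COc1c(OC(C)C)cc(Br)c(Br)c1Br)C(F)(F)F
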